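Ring A (C1–C5, C10) is grown from a five-membered ring: a 1,2,2-trimethylcyclopentane (C10, C1–C4) carries C5 as an exocyclic carbinol. Ionising C5 makes the C4–C10 bond migrate to C5, expanding the cyclopentane to ring A; the tertiary C10 cation so formed is trapped by the C8=C9 allylsilane, which closes ring B, sets C5, C9 and C10 and leaves the C8(26) methylene, all in one operation. The step exploits the quaternary C4 flanked by C5–H and the methyl-bearing C10. Its precursor is an open-chain cyclopentyl carbinol that already holds the cis-fused DE decalin, made from pulegone and attached by B-alkyl Suzuki coupling.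

Key step: step 17

Remark: atom labels C1–C30 follow the ursane numbering of the target (ring A = C1–C5 and C10, ring B = C5–C10, rings D and E = the decalin C13–C22).
Remark: compounds 1, 6, 14 and 18 are taken as purchasable; a minor C1 epimer of nitrile 5 would be carried along, because this carbon (C10) becomes a planar cation in step 17.

Step 1
Reactants: 1 2,2-dimethylcyclopentane-1,3-dione
Product: 2 (S)-3-hydroxy-2,2-dimethylcyclopentan-1-one
Conditions: (R)-2-methyl-CBS-oxazaborolidine (10 mol%), BH3·SMe2 (0.6 equiv), THF, −20 °C; MeOH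
Reagents that add atoms: none
Why: Corey–Bakshi–Shibata reduction desymmetrises the dione; with the quaternary carbon as the large group the (R)-catalyst should give the (S)-carbinol, the future C3.

Step 2
Reactants: 2 (S)-3-hydroxy-2,2-dimethylcyclopentan-1-one
Product: 3 (S)-3-(tert-butyldimethylsilyloxy)-2,2-dimethylcyclopentan-1-one
Conditions: t-BuMe2SiCl, imidazole, DMF, rt
Reagents that add atoms: tert-butyldimethylsilyl chloride (CC(C)(C)[Si](C)(C)Cl)
Why: Standard silylation masks the C3 oxygen for the basic and organometallic steps that follow.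

Step 3
Reactants: 3 (S)-3-(tert-butyldimethylsilyloxy)-2,2-dimethylcyclopentan-1-one
Product: 4 (3S)-3-(tert-butyldimethylsilyloxy)-2,2-dimethylcyclopentane-1-carbonitrile (both C1 epimers)
Conditions: TosMIC, t-BuOK, DME/EtOH, 0 → 40 °C
Reagents that add atoms: p-toluenesulfonylmethyl isocyanide (Cc1ccc(cc1)S(=O)(=O)C[N+]#[C-])
Why: The van Leusen reductive cyanation turns the ketone into the homologous nitrile; the silyloxy group cannot be eliminated because the carbon between it and the carbonyl is quaternary.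

Step 4
Reactants: 4 (3S)-3-(tert-butyldimethylsilyloxy)-2,2-dimethylcyclopentane-1-carbonitrile
Product: 5 (1R,3S)-3-(tert-butyldimethylsilyloxy)-1,2,2-trimethylcyclopentane-1-carbonitrile (methyl trans to the silyloxy group)
Conditions: LiN(i-Pr)2, THF, −78 °C; MeI, −78 → 0 °C
Reagents that add atoms: iodomethane (CI)
Why: Alkylation of the nitrile-stabilised carbanion builds the quaternary future C10 next to the gem-dimethyl carbon; iodomethane should enter anti to the silyloxy group, and this configuration is erased in step 17.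

Step 5
Reactants: 5 (1R,3S)-3-(tert-butyldimethylsilyloxy)-1,2,2-trimethylcyclopentane-1-carbonitrile; 6 (4-bromobut-1-yn-1-yl)trimethylsilane
Product: 10 1-[(1R,3S)-3-(tert-butyldimethylsilyloxy)-1,2,2-trimethylcyclopentyl]pent-4-yn-1-one, via Grignard reagent 7 (not isolated), via magnesium ketimide 8 (not isolated), via silylalkynyl ketone 9 (not isolated)
Conditions: Mg, THF (6 to 7); 5, CuBr (5 mol%), THF, reflux; 10% aq. citric acid, rt; then K2CO3, MeOH, rt
Reagents that add atoms: water (O)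
Why: Copper-catalysed Grignard addition to the nitrile stops at the ketimide, hydrolysis gives the ketone (C5), and methanolysis removes the alkynyl silyl group.

Step 6
Reactants: 10 1-[(1R,3S)-3-(tert-butyldimethylsilyloxy)-1,2,2-trimethylcyclopentyl]pent-4-yn-1-one
Product: 12 (Z)-1-[(1R,3S)-3-(tert-butyldimethylsilyloxy)-1,2,2-trimethylcyclopentyl]-5-iodo-4-[(trimethylsilyl)methyl]pent-4-en-1-one, via alkenylcopper 11 (not isolated)
Conditions: Me3SiCH2MgCl, CuBr·SMe2, Et2O, −10 °C → rt; then I2, THF, −40 → 0 °C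
Reagents that add atoms: (trimethylsilylmethyl)magnesium chloride (C[Si](C)(C)C[Mg]Cl); iodine (II)
Why: syn-Carbocupration of the terminal alkyne puts the silylmethyl group on the internal carbon (C8) and copper on C9, and iodinolysis with retention gives the Z iodide (iodine cis to CH2SiMe3); the hindered ketone is inert to the organocopper reagent.

Step 7
Reactants: 12 (Z)-1-[(1R,3S)-3-(tert-butyldimethylsilyloxy)-1,2,2-trimethylcyclopentyl]-5-iodo-4-[(trimethylsilyl)methyl]pent-4-en-1-one
Product: 13 (1S,4Z)-1-[(1R,3S)-3-(tert-butyldimethylsilyloxy)-1,2,2-trimethylcyclopentyl]-5-iodo-4-[(trimethylsilyl)methyl]pent-4-en-1-ol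
Conditions: (R)-2-methyl-CBS-oxazaborolidine (20 mol%), BH3·SMe2, THF, −20 → 0 °C; MeOH
Reagents that add atoms: none
Why: Corey–Bakshi–Shibata reduction of a tert-alkyl/primary-alkyl ketone is reagent-controlled, so the (R)-catalyst should give the (S)-carbinol at C5 whatever the configuration of the neighbouring quaternary carbon.

Step 8
Reactants: 14 (R)-(+)-pulegone
Product: 15 (2S,3R)-2,3-dimethyl-6-(propan-2-ylidene)cyclohexan-1-one
Conditions: LiN(i-Pr)2, THF, −78 °C; MeI, −78 → 0 °C
Reagents that add atoms: iodomethane (CI)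
Why: Kinetic α′-enolate alkylation, with the isopropylidene group blocking the other α-carbon, introduces the future C19 methyl next to the pulegone methyl (future C20).

Step 9
Reactants: 15 (2S,3R)-2,3-dimethyl-6-(propan-2-ylidene)cyclohexan-1-one
Product: 16 (2S,3R)-2,3-dimethylcyclohexan-1-one (trans)
Conditions: 3 M aq. HCl, reflux, acetone distilled off
Reagents that add atoms: none
Why: Acid-catalysed retro-aldol cleavage removes the isopropylidene group as acetone, and the epimerisable C2 methyl settles trans (diequatorial) to the C3 methyl, whose configuration comes from pulegone.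

Step 10
Reactants: 16 (2S,3R)-2,3-dimethylcyclohexan-1-one
Product: 17 (2S,3R)-2,3,6-trimethylcyclohexan-1-one (C6 epimers)
Conditions: LiN(i-Pr)2, THF, −78 °C; MeI
Reagents that add atoms: iodomethane (CI)
Why: Kinetic enolate formation at the unsubstituted α-CH2 followed by methylation adds the future angular methyl; the new centre is consumed in step 11.

Step 11
Reactants: 17 (2S,3R)-2,3,6-trimethylcyclohexan-1-one; 18 1-methoxybut-3-en-2-one
Product: 20 (4aR,7R,8S)-1-methoxy-4a,7,8-trimethyl-4,4a,5,6,7,8-hexahydronaphthalen-2(3H)-one, via Michael adduct 19 (not isolated)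
Conditions: KOH (0.2 equiv), MeOH, 0 °C → rt; then NaOMe, MeOH, reflux
Reagents that add atoms: none
Why: Robinson annulation: Michael addition should occur at the less hindered methyl-bearing α-carbon (C17) by axial attack on the half-chair enolate with both ring methyls equatorial, which places the angular methyl cis to the C19 methyl and trans to the C20 methyl, and the methoxy-activated methylene then condenses onto the ring ketone.

Step 12
Reactants: 20 (4aR,7R,8S)-1-methoxy-4a,7,8-trimethyl-4,4a,5,6,7,8-hexahydronaphthalen-2(3H)-one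
Product: 22 (4aR,7R,8S,8aR)-2-hydroxy-2,4a,7,8-tetramethyloctahydronaphthalen-1(2H)-one (cis-fused; C2 epimers), via tertiary allylic alcohol 21 (not isolated)
Conditions: MeLi, CeCl3, THF, −78 °C; then 1 M aq. HCl, THF, rt
Reagents that add atoms: methyllithium (C[Li]); water (O)
Why: 1,2-Addition of methyllithium to the enone carbonyl and hydrolysis of the enol ether move the ketone to C13 (alkylative 1,2-carbonyl transposition); C18 equilibrates through the enol to the cis-fused epimer, the only one that keeps the three ring-E methyls equatorial.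

Step 13
Reactants: 22 (4aR,7R,8S,8aR)-2-hydroxy-2,4a,7,8-tetramethyloctahydronaphthalen-1(2H)-one
Product: 23 (4aR,7R,8S,8aR)-2,4a,7,8-tetramethyl-4a,5,6,7,8,8a-hexahydronaphthalen-1(4H)-one
Conditions: SOCl2, pyridine, CH2Cl2, 0 °C; then DBU, rt
Reagents that add atoms: none
Why: Dehydration of the tertiary α-ketol through its chlorosulfite (E2) gives the conjugated enone, and DBU moves any exocyclic double bond into the ring.

Step 14
Reactants: 23 (4aR,7R,8S,8aR)-2,4a,7,8-tetramethyl-4a,5,6,7,8,8a-hexahydronaphthalen-1(4H)-one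
Product: 25 (4aR,7R,8S,8aR)-2,4a,7,8-tetramethyl-3,4,4a,5,6,7,8,8a-octahydronaphthalen-1-yl trifluoromethanesulfonate, via lithium enolate 24 (not isolated)
Conditions: Li[HB(s-Bu)3], THF, −78 °C; then N-(5-chloropyridin-2-yl)triflimide, −78 → 0 °C
Reagents that add atoms: N-(5-chloropyridin-2-yl)-1,1,1-trifluoro-N-(trifluoromethylsulfonyl)methanesulfonamide (O=S(=O)(N(c1ccc(Cl)cn1)S(=O)(=O)C(F)(F)F)C(F)(F)F)
Why: Conjugate hydride reduction of the β-unsubstituted enone gives the C13–C14 enolate regiospecifically, and O-triflation traps it as the tetrasubstituted enol triflate without touching C18.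

Step 15
Reactants: 25 (4aR,7R,8S,8aR)-2,4a,7,8-tetramethyl-3,4,4a,5,6,7,8,8a-octahydronaphthalen-1-yl trifluoromethanesulfonate
Product: 26 (4aR,7R,8S,8aR)-1-ethenyl-2,4a,7,8-tetramethyl-3,4,4a,5,6,7,8,8a-octahydronaphthalene
Conditions: tributyl(vinyl)stannane, Pd(PPh3)4 (5 mol%), LiCl, THF, reflux
Reagents that add atoms: tributyl(vinyl)stannane (C=C[Sn](CCCC)(CCCC)CCCC)
Why: Stille coupling of the enol triflate attaches C12 and C11 as a vinyl group and fixes the C13=C14 double bond.

Step 16
Reactants: 26 (4aR,7R,8S,8aR)-1-ethenyl-2,4a,7,8-tetramethyl-3,4,4a,5,6,7,8,8a-octahydronaphthalene; 13 (1S,4Z)-1-[(1R,3S)-3-(tert-butyldimethylsilyloxy)-1,2,2-trimethylcyclopentyl]-5-iodo-4-[(trimethylsilyl)methyl]pent-4-en-1-ol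
Product: 28 (1S,4Z)-1-[(1R,3S)-3-(tert-butyldimethylsilyloxy)-1,2,2-trimethylcyclopentyl]-7-[(4aR,7R,8S,8aR)-2,4a,7,8-tetramethyl-3,4,4a,5,6,7,8,8a-octahydronaphthalen-1-yl]-4-[(trimethylsilyl)methyl]hept-4-en-1-ol, via alkylborane 27 (not isolated)
Conditions: 9-BBN dimer, THF, rt; then 13, Pd(dppf)Cl2 (5 mol%), 3 M aq. K3PO4, DMF, rt
Reagents that add atoms: none
Why: 9-BBN adds only to the terminal vinyl group (boron on C11), and the B-alkyl Suzuki–Miyaura coupling with the vinyl iodide forms C9–C11 with retention of the Z geometry; the free hydroxyl and the allylsilane are tolerated.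

Step 17
Reactants: 28 (1S,4Z)-1-[(1R,3S)-3-(tert-butyldimethylsilyloxy)-1,2,2-trimethylcyclopentyl]-7-[(4aR,7R,8S,8aR)-2,4a,7,8-tetramethyl-3,4,4a,5,6,7,8,8a-octahydronaphthalen-1-yl]-4-[(trimethylsilyl)methyl]hept-4-en-1-ol
Product: 30 (3β)-3-(tert-butyldimethylsilyloxy)-8,14-secoursa-8(26),13-diene, via secondary triflate 29 (not isolated)
Conditions: Tf2O (1.2 equiv), 2,6-di-tert-butyl-4-methylpyridine (3 equiv), CH2Cl2, −78 → −20 °C; aq. NaHCO3
Reagents that add atoms: none
Why: Proposed new method: the secondary neopentyl triflate 29 should ionise with assistance from the antiperiplanar C4–C10 bond (Wagner–Meerwein 1,2-shift, invertive at C5), which turns the cyclopentane C10–C1–C2–C3–C4 into six-membered ring A by forming C4–C5 and leaves a tertiary cation at C10; C9 of the Z allylsilane then attacks C10 and the β-silyl cation at C8 loses the silyl group to give the C8(26) methylene. The closest known reaction types are the solvolytic ring expansion of (1-methylcyclopentyl)carbinyl sulfonates and the second ring closure of an epoxy-farnesyl allylsilane polycyclisation, which passes through the same C10 cation with its chain on C5. Ring A arises by one-carbon ring expansion (cyclopentane to cyclohexane) and ring B by 6-endo-trig attack of the alkene on the C10 cation. C5 is set by inversion at the carbinol carbon fixed in step 7, C10 and C9 by a chair-like closure with the C5 chain and C11 equatorial (methyl axial, trans-decalin; C9 follows from the Z alkene geometry), and C3 is carried over unchanged. The step needs migration of the quaternary C4 rather than C1 or methyl, which the higher migratory aptitude of the tertiary carbon and relief of the C4/C10 congestion should secure, and it needs ring closure to outrun proton loss, which the nucleophilic allylsilane held in a six-membered array should provide; the alkene cannot reach C5 itself because only 4-exo or 5-endo modes are open to it. The old configuration at C10 is erased, so both epimers of 28 would converge.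

Step 18
Reactants: 30 (3β)-3-(tert-butyldimethylsilyloxy)-8,14-secoursa-8(26),13-diene
Product: 31 8,14-secoursa-8(26),13-dien-3β-ol (CNP0210309.1)
Conditions: Bu4NF, THF, 60 °C
Reagents that add atoms: none
Why: Fluoride desilylation frees the hindered 3β-hydroxyl under non-acidic conditions that leave the exocyclic and tetrasubstituted alkenes in place.

Compound list
1 | 2,2-dimethylcyclopentane-1,3-dione | CC1(C)C(=O)CCC1=O | starting material
2 | (S)-3-hydroxy-2,2-dimethylcyclopentan-1-one | CC1(C)[C@@H](O)CCC1=O | intermediate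
3 | (S)-3-(tert-butyldimethylsilyloxy)-2,2-dimethylcyclopentan-1-one | CC1(C)[C@@H](O[Si](C)(C)C(C)(C)C)CCC1=O | intermediate
4 | (3S)-3-(tert-butyldimethylsilyloxy)-2,2-dimethylcyclopentane-1-carbonitrile, C1 epimers | CC1(C)[C@@H](O[Si](C)(C)C(C)(C)C)CCC1C#N | intermediate
5 | (1R,3S)-3-(tert-butyldimethylsilyloxy)-1,2,2-trimethylcyclopentane-1-carbonitrile | CC1(C)[C@@H](O[Si](C)(C)C(C)(C)C)CC[C@@]1(C)C#N | intermediate
6 | (4-bromobut-1-yn-1-yl)trimethylsilane | C[Si](C)(C)C#CCCBr | starting material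
7 | [4-(trimethylsilyl)but-3-yn-1-yl]magnesium bromide | C[Si](C)(C)C#CCC[Mg]Br | intermediate
8 | N-(bromomagnesio) ketimine of 9 | CC1(C)[C@@H](O[Si](C)(C)C(C)(C)C)CC[C@@]1(C)C(=N[Mg]Br)CCC#C[Si](C)(C)C | intermediate
9 | 1-[(1R,3S)-3-(tert-butyldimethylsilyloxy)-1,2,2-trimethylcyclopentyl]-5-(trimethylsilyl)pent-4-yn-1-one | CC1(C)[C@@H](O[Si](C)(C)C(C)(C)C)CC[C@@]1(C)C(=O)CCC#C[Si](C)(C)C | intermediate
10 | 1-[(1R,3S)-3-(tert-butyldimethylsilyloxy)-1,2,2-trimethylcyclopentyl]pent-4-yn-1-one | CC1(C)[C@@H](O[Si](C)(C)C(C)(C)C)CC[C@@]1(C)C(=O)CCC#C | intermediate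
11 | alkenylcopper from 10 (copper on C9, cis to CH2SiMe3) | CC1(C)[C@@H](O[Si](C)(C)C(C)(C)C)CC[C@@]1(C)C(=O)CC/C(C[Si](C)(C)C)=C/[Cu] | intermediate
12 | (Z)-1-[(1R,3S)-3-(tert-butyldimethylsilyloxy)-1,2,2-trimethylcyclopentyl]-5-iodo-4-[(trimethylsilyl)methyl]pent-4-en-1-one | CC1(C)[C@@H](O[Si](C)(C)C(C)(C)C)CC[C@@]1(C)C(=O)CC/C(C[Si](C)(C)C)=C/I | intermediate
13 | (1S,4Z)-1-[(1R,3S)-3-(tert-butyldimethylsilyloxy)-1,2,2-trimethylcyclopentyl]-5-iodo-4-[(trimethylsilyl)methyl]pent-4-en-1-ol | CC1(C)[C@@H](O[Si](C)(C)C(C)(C)C)CC[C@@]1(C)[C@@H](O)CC/C(C[Si](C)(C)C)=C/I | intermediate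
14 | (R)-(+)-pulegone, (5R)-5-methyl-2-(propan-2-ylidene)cyclohexan-1-one | CC(C)=C1CC[C@@H](C)CC1=O | starting material
15 | (2S,3R)-2,3-dimethyl-6-(propan-2-ylidene)cyclohexan-1-one | CC(C)=C1CC[C@@H](C)[C@H](C)C1=O | intermediate
16 | (2S,3R)-2,3-dimethylcyclohexan-1-one (trans) | C1CC[C@@H](C)[C@H](C)C1=O | intermediate
17 | (2S,3R)-2,3,6-trimethylcyclohexan-1-one, C6 epimers | CC1CC[C@@H](C)[C@H](C)C1=O | intermediate
18 | 1-methoxybut-3-en-2-one | COCC(=O)C=C | starting material
19 | (2R,5R,6S)-2-(4-methoxy-3-oxobutyl)-2,5,6-trimethylcyclohexan-1-one | COCC(=O)CC[C@@]1(C)CC[C@@H](C)[C@H](C)C1=O | intermediate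
20 | (4aR,7R,8S)-1-methoxy-4a,7,8-trimethyl-4,4a,5,6,7,8-hexahydronaphthalen-2(3H)-one | O=C1CC[C@@]2(C)CC[C@@H](C)[C@H](C)C2=C1OC | intermediate
21 | (4aR,7R,8S)-1-methoxy-2,4a,7,8-tetramethyl-2,3,4,4a,5,6,7,8-octahydronaphthalen-2-ol, C2 epimers | CC1(O)CC[C@@]2(C)CC[C@@H](C)[C@H](C)C2=C1OC | intermediate
22 | (4aR,7R,8S,8aR)-2-hydroxy-2,4a,7,8-tetramethyloctahydronaphthalen-1(2H)-one, cis-fused, C2 epimers | CC1(O)CC[C@@]2(C)CC[C@@H](C)[C@H](C)[C@H]2C1=O | intermediate
23 | (4aR,7R,8S,8aR)-2,4a,7,8-tetramethyl-4a,5,6,7,8,8a-hexahydronaphthalen-1(4H)-one | CC1=CC[C@@]2(C)CC[C@@H](C)[C@H](C)[C@H]2C1=O | intermediate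
24 | lithium enolate of the 2,3-dihydro derivative of 23 (C13–C14 enolate) | [Li]OC1=C(C)CC[C@@]2(C)CC[C@@H](C)[C@H](C)[C@@H]12 | intermediate
25 | (4aR,7R,8S,8aR)-2,4a,7,8-tetramethyl-3,4,4a,5,6,7,8,8a-octahydronaphthalen-1-yl trifluoromethanesulfonate | O=S(=O)(OC1=C(C)CC[C@@]2(C)CC[C@@H](C)[C@H](C)[C@@H]12)C(F)(F)F | intermediate
26 | (4aR,7R,8S,8aR)-1-ethenyl-2,4a,7,8-tetramethyl-3,4,4a,5,6,7,8,8a-octahydronaphthalene (8a-H cis to 4a-methyl and 8-methyl, 7-methyl trans) | C=CC1=C(C)CC[C@@]2(C)CC[C@@H](C)[C@H](C)[C@@H]12 | intermediate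
27 | 9-{2-[(4aR,7R,8S,8aR)-2,4a,7,8-tetramethyl-3,4,4a,5,6,7,8,8a-octahydronaphthalen-1-yl]ethyl}-9-borabicyclo[3.3.1]nonane | C(CC1=C(C)CC[C@@]2(C)CC[C@@H](C)[C@H](C)[C@@H]12)B1C2CCCC1CCC2 | intermediate
28 | (1S,4Z)-1-[(1R,3S)-3-(tert-butyldimethylsilyloxy)-1,2,2-trimethylcyclopentyl]-7-[(4aR,7R,8S,8aR)-2,4a,7,8-tetramethyl-3,4,4a,5,6,7,8,8a-octahydronaphthalen-1-yl]-4-[(trimethylsilyl)methyl]hept-4-en-1-ol | CC1(C)[C@@H](O[Si](C)(C)C(C)(C)C)CC[C@@]1(C)[C@@H](O)CC/C(C[Si](C)(C)C)=C/CCC1=C(C)CC[C@@]2(C)CC[C@@H](C)[C@H](C)[C@@H]12 | intermediate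
29 | trifluoromethanesulfonate of 28 at the C5 carbinol | CC1(C)[C@@H](O[Si](C)(C)C(C)(C)C)CC[C@@]1(C)[C@@H](OS(=O)(=O)C(F)(F)F)CC/C(C[Si](C)(C)C)=C/CCC1=C(C)CC[C@@]2(C)CC[C@@H](C)[C@H](C)[C@@H]12 | intermediate
30 | (3β)-3-(tert-butyldimethylsilyloxy)-8,14-secoursa-8(26),13-diene (5α-H, 9α-H, 10β-methyl) | C=C1CC[C@H]2C(C)(C)[C@@H](O[Si](C)(C)C(C)(C)C)CC[C@]2(C)[C@H]1CCC1=C(C)CC[C@@]2(C)CC[C@@H](C)[C@H](C)[C@@H]12 | intermediate
31 | 8,14-secoursa-8(26),13-dien-3β-ol, CNP0210309.1 (3β-OH, 5α-H, 9α-H, 10β-Me, 17β-Me, 18β-H, 19β-Me, 20α-Me) | C=C1CC[C@H]2C(C)(C)[C@@H](O)CC[C@]2(C)[C@H]1CCC1=C(C)CC[C@@]2(C)CC[C@@H](C)[C@H](C)[C@@H]12 | target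

Total step count: 18. Longest linear sequence: 11 steps (steps 8 to 18, from pulegone 14); the other branch (steps 1 to 7, then 16 to 18) has 10.

Steps most likely to fail

1. Step 17 (Proposed new method). The ring bond to C1 or the methyl group may migrate instead of C4, the C10 cation may lose a proton before ring B closes, the closure may give some cis-fused decalin, or the silyl ether oxygen may attack C5. The fallback separates ring expansion from ring-B closure with known reactions; it sets out from 10 and comes back at 30. Corey–Bakshi–Shibata reduction of 10 (same catalyst as step 7) would give (S)-1-[(1R,3S)-3-(tert-butyldimethylsilyloxy)-1,2,2-trimethylcyclopentyl]pent-4-yn-1-ol F1, and MsCl/Et3N its methanesulfonate F2. Buffered solvolysis of F2 (acetone/water, 2,6-lutidine, 50 °C) is the known Wagner–Meerwein ring expansion of a (1-methylcyclopentyl)carbinyl sulfonate with capture of the tertiary cation by water; it should give the ring-A cyclohexanol (2S,4S)-2-(but-3-yn-1-yl)-4-(tert-butyldimethylsilyloxy)-1,3,3-trimethylcyclohexan-1-ol F3 (C1 epimers), with C5 already inverted to the required configuration. Carbocupration and iodination as in step 6 would give the vinyl iodide (2S,4S)-4-(tert-butyldimethylsilyloxy)-2-{(Z)-4-iodo-3-[(trimethylsilyl)methyl]but-3-en-1-yl}-1,3,3-trimethylcyclohexan-1-ol F4, and Suzuki coupling with 27 as in step 16 the tertiary alcohol (2S,4S)-4-(tert-butyldimethylsilyloxy)-1,3,3-trimethyl-2-{(3Z)-6-[(4aR,7R,8S,8aR)-2,4a,7,8-tetramethyl-3,4,4a,5,6,7,8,8a-octahydronaphthalen-1-yl]-3-[(trimethylsilyl)methyl]hex-3-en-1-yl}cyclohexan-1-ol F5. SnCl4 in CH2Cl2 at −78 °C would then ionise the tertiary alcohol and the allylsilane would close ring B (tertiary-carbinol-initiated cation–olefin cyclisation with allylsilane termination), giving 30.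

2. Step 11. The Michael addition may occur at the other methyl-bearing α-carbon (next to the C20 methyl), its facial selectivity may be poor, or the vinyl ketone may polymerise under base. The fallback sets out from 17 and comes back at 20. Kinetic deprotonation at the less hindered methine (LiN(i-Pr)2, −78 °C) and silylation would give trimethyl{[(5R,6S)-2,5,6-trimethylcyclohex-1-en-1-yl]oxy}silane F6. A Mukaiyama–Michael addition of F6 to 18 (TiCl4, CH2Cl2, −78 °C) would give 19 regiospecifically, and 19 would be cyclised separately (NaOMe, MeOH, reflux) to 20.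

3. Step 5. Addition of the Grignard reagent to a nitrile flanked by two quaternary carbons may be too slow, and the hindered ketimine may hydrolyse incompletely. The fallback sets out from 5 and comes back at 9 (then 10 by the same methanolysis). Reduction with i-Bu2AlH (toluene, −78 °C, aqueous acid work-up) would give (1R,3S)-3-(tert-butyldimethylsilyloxy)-1,2,2-trimethylcyclopentane-1-carbaldehyde F7. Addition of 7 to the aldehyde would give 1-[(1R,3S)-3-(tert-butyldimethylsilyloxy)-1,2,2-trimethylcyclopentyl]-5-(trimethylsilyl)pent-4-yn-1-ol F8 (carbinol epimers), and Swern oxidation would give 9.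

Further compounds
F1 | step 17 | (S)-1-[(1R,3S)-3-(tert-butyldimethylsilyloxy)-1,2,2-trimethylcyclopentyl]pent-4-yn-1-ol | CC1(C)[C@@H](O[Si](C)(C)C(C)(C)C)CC[C@@]1(C)[C@@H](O)CCC#C
F2 | step 17 | methanesulfonate of F1 | CC1(C)[C@@H](O[Si](C)(C)C(C)(C)C)CC[C@@]1(C)[C@@H](OS(C)(=O)=O)CCC#C
F3 | step 17 | (2S,4S)-2-(but-3-yn-1-yl)-4-(tert-butyldimethylsilyloxy)-1,3,3-trimethylcyclohexan-1-ol, C1 epimers | C#CCC[C@H]1C(C)(C)[C@@H](O[Si](C)(C)C(C)(C)C)CCC1(C)O
F4 | step 17 | (2S,4S)-4-(tert-butyldimethylsilyloxy)-2-{(Z)-4-iodo-3-[(trimethylsilyl)methyl]but-3-en-1-yl}-1,3,3-trimethylcyclohexan-1-ol | I/C=C(C[Si](C)(C)C)/CC[C@H]1C(C)(C)[C@@H](O[Si](C)(C)C(C)(C)C)CCC1(C)O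
F5 | step 17 | (2S,4S)-4-(tert-butyldimethylsilyloxy)-1,3,3-trimethyl-2-{(3Z)-6-[(4aR,7R,8S,8aR)-2,4a,7,8-tetramethyl-3,4,4a,5,6,7,8,8a-octahydronaphthalen-1-yl]-3-[(trimethylsilyl)methyl]hex-3-en-1-yl}cyclohexan-1-ol | C[Si](C)(C)C/C(=C\CCC1=C(C)CC[C@@]2(C)CC[C@@H](C)[C@H](C)[C@@H]12)CC[C@H]1C(C)(C)[C@@H](O[Si](C)(C)C(C)(C)C)CCC1(C)O
F6 | step 11 | trimethyl{[(5R,6S)-2,5,6-trimethylcyclohex-1-en-1-yl]oxy}silane | CC1=C(O[Si](C)(C)C)[C@@H](C)[C@H](C)CC1
F7 | step 5 | (1R,3S)-3-(tert-butyldimethylsilyloxy)-1,2,2-trimethylcyclopentane-1-carbaldehyde | CC1(C)[C@@H](O[Si](C)(C)C(C)(C)C)CC[C@@]1(C)C=O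
F8 | step 5 | 1-[(1R,3S)-3-(tert-butyldimethylsilyloxy)-1,2,2-trimethylcyclopentyl]-5-(trimethylsilyl)pent-4-yn-1-ol, carbinol epimers | CC1(C)[C@@H](O[Si](C)(C)C(C)(C)C)CC[C@@]1(C)C(O)CCC#C[Si](C)(C)C
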